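Seconds are the scale of this flask, so you read it by τ, the time at which 50% of the L charged is gone.

| setting | beta | zeta | flask |
|---|---|---|---|
| L | 2 mM | 2 mM | 2.0 mM |
| J | 0.15 mM | 0.60 mM | 0.30 mM |
| remark | run made earlier | run made earlier |  |

- beta (time / s: D / %, L / %): 15.0: 15.1, 81.2; 40.0: 34.6, 63.2; 80.0: 53.5, 45.1; 120: 65.2, 34.8
- zeta (time / s: D / %, L / %): 10.0: 36.1, 50.8; 20.0: 62.9, 28.0; 50.0: 92.7, 5.5; 120: 99.0, 0

(scatter of a reading: 1 percentage point)

* factor on the rate of making D when 50% of the L are converted if J is charged twice over
* factor on the rate when 50% of the L are converted if J is charged at 1.5 mM instead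

Your flask holds 2.0 mM L and 0.30 mM J. Interpolating the L readings, beta reaches that mark at 69.2 s and zeta at 10.4 s. So the working order n, the power of the J charge that the inverse of τ follows, reads 1.37, above first order.

I reckon from both ends and join them. Inside the runs, doubling J to 0.60 mM gives 2.59, and your flask should reach the mark near 26.8 s. Expect D under 50% then: zeta's first reading falls short of the charge by 13 percentage points, so some L sits bound on J.

Don't stretch n past zeta's charge. Zeta reaches the mark sooner than beta, so whatever slows beta has less time there. I take first order from 0.60 mM to 1.5 mM, which gives 6.46.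

The forecast says 2.3 and 6.2, holding that “J dies with time, not a fixed poison”. Mine stand higher on both.

The simulation gives 2.58 and 6.30.

    L + J → E (k = 270 M⁻¹ s⁻¹)
    E → J + D (k = 0.250 s⁻¹)
    J ⇌ G (K = 5.80, k = 0.0460 s⁻¹)

So in this flask the order from 0.30 mM to 0.60 mM is 1.37, close to n, while from 0.60 mM to 1.5 mM it is 0.974. The largest single effect behind the excess over first order is J parking as G, a form outside the working round: in the run without J ⇌ G, the apparent order in J at 50% conversion is 1.0 instead of 1.5.

The readings were computed on assumed constants; noise was put on by code.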